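**Analysis of the target**

Target 20 is a C20 diterpenoid lactone with a trans-fused bicyclo[5.3.0]decane core. Atoms are numbered as in the halimane skeleton (C1 to C20); compound numbers carry no letter. Ring A is the cyclopentane C1–C2–C3–C4–C5, ring B the cycloheptanone C1–C10–C9–C8–C7–C6–C5, and a C11–C12 chain on C9 carries a β-substituted butenolide (C13 to C16). There are five stereocentres: C1 (S), C3 (R, secondary OH), C5 (S, tertiary OH), C8 (R, methyl) and C9 (S, quaternary). On ring A the C3 hydroxyl, the C5 hydroxyl and the C1–C10 bond lie on one face, so C6 leaves C5 on the other face; on ring B the C8 and C9 methyls are cis. The feature that invites the strategy is the β-ketol C10(=O)–C1(H)–C5(OH): its C1–C5 bond is the one bond common to ring A and ring B. A retro-aldol cut there opens both rings at once to a cyclodecane-1,6-dione (carbonyls at C5 and C10), which is the cleavage product of a C5=C10 olefin in an ordinary decalin. Sensitive groups are the β-ketol (retro-aldol, dehydration to the C1=C5 enone, epimerisable C1) and the butenolide (acidic C16–H, Michael acceptor, reducible). The synthesis is hard because C4 (gem-dimethyl) flanks the tertiary carbinol C5 and quaternary C9 flanks the C10 ketone. In addition, the two halves of the seco-diketone (C1–C5 and C6–C10) are constitutionally almost alike, so the aldol can close in either sense.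

**Retrosynthetic reasoning**

20 to 18 (C1–C5). The ring-fusion bond is cut by a retro-aldol, giving the ten-membered hydroxy diketone 18 with three stereocentres (C3, C8, C9) instead of five. Forward, a transannular aldol must form C1–C5, close both rings and set C1 and C5. The competing C6-to-C10 closure is handled through the C3 hydroxyl: only the wanted adduct is a cis-1,3-diol (O3/O5) that an arylboronic acid can bridge, as in 19, so a reversible aldol manifold can drain into it.

18 to 16 (C5=C10). Both carbonyls are joined into the tetrasubstituted olefin of the Δ5(10)-octalin 16. This trades a medium ring for two six-membered rings whose stereocentres sit in separate rings and can be set independently. Forward, ozonolysis must cleave the electron-rich olefin and spare the butenolide.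

16 to 11 (butenolide). The butenolide is cut back to the allyl group of 11. The terminal allyl carbon becomes C13 after hydroformylation to 12, condensation with glyoxylic acid 13 and reduction. An allyl group is chosen because it is the best electrophile for building quaternary C9 and is inert in the cationic ring closure.

11 to 10 to 9 (C4–C5 and the C3 oxygen). Ring A of the octalin is opened at C4–C5 to the (R)-epoxide 10, made from triene 9. Forward, an epoxy-olefin cyclisation forms ring A with its gem-dimethyl group and the C3 carbinol of fixed configuration. Loss of H5 from the C10 cation gives the C5=C10 olefin.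

9 to 6 + 7 (C1–C10). The sp2–sp3 bond is cut to enol triflate 6 and the homoprenyl bromide 7, used as Grignard reagent 8. The triflate is regiodefined because C9 is quaternary.

6 to 4 to 1 + 2 (C8 methyl, C9–C11). Ketone 4 comes from enone 1 by catalytic asymmetric conjugate addition of a methyl group and allylation of the enolate with 2 anti to the new methyl.

**Alternatives that were turned down**

Alternative 1: the textbook route, one ring at a time. Disconnection: C6–C7 of ring B and C1–C10 by acylation. A chiral 3-oxygenated 2,2-dimethylcyclopentanone would be acylated at C1 with an acyclic acid fragment holding C8 and C9, vinylated at C5, and ring B closed by ring-closing metathesis of diene A1, followed by olefin reduction. Turned down because the vicinal tertiary/quaternary pair C8/C9 must be made in an open chain without ring control. Vinyl addition to the C5 ketone next to C4 has to be steered trans to the C3 oxygen by reagent choice. The new olefin must be reduced in the presence of the butenolide. Every ring and stereocentre is bought separately, so the sequence would clearly exceed the ten steps used here.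

Alternative 2: intramolecular (4+3) cycloaddition. Disconnection: C1–C5 and C8–C9 together. The oxyallyl cation from bromo ketone A2 would add to its tethered silyl dienol ether to give cycloadduct A3, then reduction of C6=C7 and desilylation. It is attractive because the precursor has one stereocentre. Turned down because the diene terminus C5 is fully substituted and neopentylic, which disfavours the s-cis geometry and bond formation there. Four stereocentres (C1, C5, C8, C9) would have to follow from the remote C3 centre, the oxyallyl geometry and the endo/exo mode all at once. The C6=C7 olefin again needs chemoselective reduction.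

Alternative 3: pinacol-type 1,2-shift of a decalin. Disconnection: migration of C5 from C10 to C1. Diol mesylate A4 would rearrange under base with inversion at C1 to the hydroazulenone. The step is regio- and stereospecific. Turned down because A4 has six stereocentres and three contiguous oxygenated carbons (C1, C10, C5), one more stereocentre than 20. Placing the leaving group on C1 and not on C6 of a C5=C10 precursor is the same differentiation problem moved upstream, with no group to solve it. The precursor costs more than the step wins.

Key step: step 10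

Assumption (remark on the chemistry): the configuration of 20 at C1 and C5, with O3, O5 and the C10 carbonyl carbon on one face of ring A, is taken to be the thermodynamically preferred outcome of the reversible aldol once O3 and O5 are tied into the six-membered boronate 19.

**Route**

Step 1
Reactants: 1 2-methylcyclohex-2-en-1-one; 2 allyl bromide
Product: 4 (2S,3R)-2,3-dimethyl-2-(prop-2-en-1-yl)cyclohexan-1-one, via aluminium enolate 3 (not isolated)
Conditions: AlMe3 (1.4 equiv), Cu(O2CC4H3S) (copper thiophene-2-carboxylate, 2 mol %), BINOL-derived N,N-bis(1-phenylethyl)phosphoramidite (4 mol %, antipode that gives 3R), Et2O, −30 °C; then MeLi (1.1 equiv), THF/DMPU, 2 (3 equiv), −30 to 0 °C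
Reagents that add atoms: trimethylaluminium, C[Al](C)C
Why: Copper-catalysed asymmetric conjugate addition sets C8 (R) under ligand control; the enolate 3, activated as its lithium aluminate, is allylated on the face anti to the adjacent methyl group, which should set quaternary C9 (S) with the two methyls cis.

Step 2
Reactants: 4 (2S,3R)-2,3-dimethyl-2-(prop-2-en-1-yl)cyclohexan-1-one
Product: 6 (5R,6S)-5,6-dimethyl-6-(prop-2-en-1-yl)cyclohex-1-en-1-yl trifluoromethanesulfonate, via potassium enolate 5 (not isolated)
Conditions: KN(SiMe3)2 (1.2 equiv), THF, −78 °C; then PhNTf2 (1.2 equiv), −78 to 0 °C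
Reagents that add atoms: N-phenylbis(trifluoromethanesulfonimide), O=S(=O)(N(c1ccccc1)S(=O)(=O)C(F)(F)F)C(F)(F)F
Why: Enol triflate formation; the ketone can enolise only toward C5 because C9 is quaternary, so the C5=C10 enolate and its triflate are regiodefined and no stereocentre is touched.

Step 3
Reactants: 6 (5R,6S)-5,6-dimethyl-6-(prop-2-en-1-yl)cyclohex-1-en-1-yl trifluoromethanesulfonate; 7 5-bromo-2-methylpent-2-ene
Product: 9 (5R,6S)-5,6-dimethyl-1-(4-methylpent-3-en-1-yl)-6-(prop-2-en-1-yl)cyclohex-1-ene, via Grignard reagent 8 (not isolated)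
Conditions: 7, Mg, THF, 25 °C; then 6, Fe(acac)3 (5 mol %), THF/N-methylpyrrolidone, −30 °C
Reagents that add atoms: none
Why: Iron-catalysed Kumada-type coupling of an alkenyl triflate with a primary alkyl Grignard reagent forms C1–C10 at low temperature, fast enough to outrun β-hydride elimination and tolerant of the hindered position next to C9.

Step 4
Reactants: 9 (5R,6S)-5,6-dimethyl-1-(4-methylpent-3-en-1-yl)-6-(prop-2-en-1-yl)cyclohex-1-ene
Product: 10 (3R)-3-{2-[(5R,6S)-5,6-dimethyl-6-(prop-2-en-1-yl)cyclohex-1-en-1-yl]ethyl}-2,2-dimethyloxirane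
Conditions: D-fructose-derived ketone catalyst (0.3 equiv), KHSO5 (as 2KHSO5·KHSO4·K2SO4, 1.1 equiv), K2CO3, Bu4NHSO4 (cat.), MeCN/CH2(OMe)2/aqueous Na2B4O7 buffer, 0 °C
Reagents that add atoms: potassium peroxymonosulfate, [K+].[O-]S(=O)(=O)OO
Why: Shi epoxidation; the chiral dioxirane should prefer the unhindered isopropylidene olefin over the ring olefin shielded by quaternary C9 and over the electron-poorer vinyl group. The spiro transition-state model predicts the R epoxide (future C3) from the D-fructose-derived ketone, and the enantiomeric ketone is available if the sense is opposite.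

Step 5
Reactants: 10 (3R)-3-{2-[(5R,6S)-5,6-dimethyl-6-(prop-2-en-1-yl)cyclohex-1-en-1-yl]ethyl}-2,2-dimethyloxirane
Product: 11 (2R,5S,6R)-1,1,5,6-tetramethyl-5-(prop-2-en-1-yl)-1,2,3,4,5,6,7,8-octahydronaphthalen-2-ol
Conditions: MeAlCl2 (1.5 equiv), CH2Cl2, −78 °C; then Et3N/MeOH, aqueous NaHCO3
Reagents that add atoms: none
Why: Lewis-acid epoxy-olefin cyclisation, known for 1-(3,4-epoxyalkyl)cyclohexenes: the ring olefin attacks the tertiary epoxide carbon C4 through C5 with inversion at C4, C3 keeps its C–O bond and configuration, and the tertiary C10 cation (the same cation from which halim-5(10)-enes arise) should lose H5 to give the more substituted C5=C10 olefin, so no new stereocentre remains.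

Step 6
Reactants: 11 (2R,5S,6R)-1,1,5,6-tetramethyl-5-(prop-2-en-1-yl)-1,2,3,4,5,6,7,8-octahydronaphthalen-2-ol
Product: 12 4-[(1S,2R,6R)-6-hydroxy-1,2,5,5-tetramethyl-1,2,3,4,5,6,7,8-octahydronaphthalen-1-yl]butanal
Conditions: Rh(acac)(CO)2 (1 mol %), Xantphos (2 mol %), CO/H2 (1:1, 10 bar), toluene, 70 °C
Reagents that add atoms: carbon monoxide, [C-]#[O+]
Why: Linear-selective hydroformylation of the terminal olefin with a wide-bite-angle diphosphine; the tetrasubstituted olefin is inert and the free alcohol is tolerated, and the new aldehyde carbon becomes C16 with C13 as its α-carbon.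

Step 7
Reactants: 12 4-[(1S,2R,6R)-6-hydroxy-1,2,5,5-tetramethyl-1,2,3,4,5,6,7,8-octahydronaphthalen-1-yl]butanal; 13 glyoxylic acid (used as monohydrate)
Product: 14 5-hydroxy-4-{2-[(1S,2R,6R)-6-hydroxy-1,2,5,5-tetramethyl-1,2,3,4,5,6,7,8-octahydronaphthalen-1-yl]ethyl}furan-2(5H)-one (both configurations at the lactol carbon)
Conditions: morpholine hydrochloride (1.1 equiv), 1,4-dioxane/H2O (9:1), 80 °C
Reagents that add atoms: none
Why: Amine-mediated Mannich-type aldol condensation of an enolisable aldehyde with glyoxylic acid; the resulting 2-substituted 4-oxobut-2-enoic acid closes to the γ-hydroxybutenolide, which places C14/C15 on C13, and the lactol centre is removed in step 8.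

Step 8
Reactants: 14 5-hydroxy-4-{2-[(1S,2R,6R)-6-hydroxy-1,2,5,5-tetramethyl-1,2,3,4,5,6,7,8-octahydronaphthalen-1-yl]ethyl}furan-2(5H)-one
Product: 16 4-{2-[(1S,2R,6R)-6-hydroxy-1,2,5,5-tetramethyl-1,2,3,4,5,6,7,8-octahydronaphthalen-1-yl]ethyl}furan-2(5H)-one, via sodium hydroxy enoate 15 (not isolated)
Conditions: NaBH4 (2 equiv), THF/MeOH, 0 °C; then 1 M HCl to pH 2, 25 °C
Reagents that add atoms: none
Why: Borohydride reduces the masked aldehyde of the ring-opened hydroxybutenolide to the (Z)-4-hydroxy enoate 15, which lactonises on acidification to the β-substituted butenolide; the conjugated ester function is not reduced at 0 °C.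

Step 9
Reactants: 16 4-{2-[(1S,2R,6R)-6-hydroxy-1,2,5,5-tetramethyl-1,2,3,4,5,6,7,8-octahydronaphthalen-1-yl]ethyl}furan-2(5H)-one
Product: 18 4-{2-[(1S,2R,7R)-7-hydroxy-1,2,6,6-tetramethyl-5,10-dioxocyclodecyl]ethyl}furan-2(5H)-one, via ozonide 17 (not isolated)
Conditions: O3, CH2Cl2, −78 °C (Sudan Red 7B as end-point indicator); then PPh3 (1.5 equiv), −78 to 25 °C
Reagents that add atoms: ozone, [O-][O+]=O
Why: Ozonolysis of a Δ9,10-octalin-type olefin to the cyclodecane-1,6-dione; ozone is electrophilic and should take the tetrasubstituted olefin well before the electron-poor butenolide olefin, and C3, C8 and C9 are untouched. Compound 18 is drawn in the open form; ring-chain tautomerism between the C3 hydroxyl and C10 is possible.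

Step 10
Reactants: 18 4-{2-[(1S,2R,7R)-7-hydroxy-1,2,6,6-tetramethyl-5,10-dioxocyclodecyl]ethyl}furan-2(5H)-one
Product: 20 (2R,3aS,5S,6R,8aS)-2,8a-dihydroxy-1,1,5,6-tetramethyl-5-[2-(5-oxo-2,5-dihydrofuran-3-yl)ethyl]octahydroazulen-4(1H)-one, via cyclic phenylboronate 19 (not isolated)
Conditions: PhB(OH)2 (1.2 equiv), DBU (0.2 equiv), 4 Å molecular sieves, toluene, 25 to 40 °C; then pinacol (3 equiv), MeOH, 25 °C
Reagents that add atoms: none
Why: DBU reversibly enolises the two ketones of 18, each of which has only one enolisable side (C10 toward C1, C5 toward C6), and the C1 enolate adds across the ring to the C5 carbonyl; this is the transannular aldol addition long known for cyclodecane-1,6-diones, which collapse to bicyclo[5.3.0]decanolones. The new C1–C5 bond closes the cyclopentane in a 5-(enolexo)-exo-trig mode and, because it bisects the ten-membered ring, leaves the cycloheptanone C1–C10–C9–C8–C7–C6–C5 as the other half without a separate closure. The step must prefer C1-to-C5 over the constitutionally similar C6-to-C10 aldol; the C3 hydroxyl of the substrate secures this, because only the C1-to-C5 adduct with O5 cis to O3 is a cis-cyclopentane-1,3-diol, the motif that boronic acids bridge as a six-membered ester (19). Aldol and retro-aldol steps of the unbound isomers stay reversible under DBU, so regio- and stereoisomers should drain into 19, in which retro-aldol cleavage is blocked. C5 is therefore set by the C3 stereocentre through the boron bridge. C1 is set relative to C5 by the closed, hydrogen-bonded or boron-bridged transition state that puts the C10 carbonyl cis to O5 (trans ring fusion); it stays correctable by enolisation, and the O5–H···O=C10 hydrogen bond in the freed product favours the same epimer. Exchange with pinacol then releases 20 under neutral conditions that spare the β-ketol and the butenolide.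

**Compound list**

1 | 2-methylcyclohex-2-en-1-one | CC1=CCCCC1=O | starting material
2 | allyl bromide (3-bromoprop-1-ene) | C=CCBr | starting material
3 | dimethyl{[(3R)-2,3-dimethylcyclohex-1-en-1-yl]oxy}alumane (aluminium enolate) | C[C@@H]1CCCC(O[Al](C)C)=C1C | intermediate
4 | (2S,3R)-2,3-dimethyl-2-(prop-2-en-1-yl)cyclohexan-1-one | C[C@@H]1CCCC(=O)[C@@]1(C)CC=C | intermediate
5 | potassium (5R,6S)-5,6-dimethyl-6-(prop-2-en-1-yl)cyclohex-1-en-1-olate | C[C@@H]1CCC=C([O-])[C@@]1(C)CC=C.[K+] | intermediate
6 | (5R,6S)-5,6-dimethyl-6-(prop-2-en-1-yl)cyclohex-1-en-1-yl trifluoromethanesulfonate | C[C@@H]1CCC=C(OS(=O)(=O)C(F)(F)F)[C@@]1(C)CC=C | intermediate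
7 | 5-bromo-2-methylpent-2-ene | CC(C)=CCCBr | starting material
8 | (4-methylpent-3-en-1-yl)magnesium bromide | CC(C)=CCC[Mg]Br | intermediate
9 | (5R,6S)-5,6-dimethyl-1-(4-methylpent-3-en-1-yl)-6-(prop-2-en-1-yl)cyclohex-1-ene | C[C@@H]1CCC=C(CCC=C(C)C)[C@@]1(C)CC=C | intermediate
10 | (3R)-3-{2-[(5R,6S)-5,6-dimethyl-6-(prop-2-en-1-yl)cyclohex-1-en-1-yl]ethyl}-2,2-dimethyloxirane | C[C@@H]1CCC=C(CC[C@H]2OC2(C)C)[C@@]1(C)CC=C | intermediate
11 | (2R,5S,6R)-1,1,5,6-tetramethyl-5-(prop-2-en-1-yl)-1,2,3,4,5,6,7,8-octahydronaphthalen-2-ol | C[C@@H]1CCC2=C(CC[C@@H](O)C2(C)C)[C@@]1(C)CC=C | intermediate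
12 | 4-[(1S,2R,6R)-6-hydroxy-1,2,5,5-tetramethyl-1,2,3,4,5,6,7,8-octahydronaphthalen-1-yl]butanal | C[C@@H]1CCC2=C(CC[C@@H](O)C2(C)C)[C@@]1(C)CCCC=O | intermediate
13 | glyoxylic acid | O=CC(=O)O | starting material
14 | 5-hydroxy-4-{2-[(1S,2R,6R)-6-hydroxy-1,2,5,5-tetramethyl-1,2,3,4,5,6,7,8-octahydronaphthalen-1-yl]ethyl}furan-2(5H)-one (lactol carbon unassigned) | C[C@@H]1CCC2=C(CC[C@@H](O)C2(C)C)[C@@]1(C)CCC1=CC(=O)OC1O | intermediate
15 | sodium (2Z)-4-hydroxy-3-{2-[(1S,2R,6R)-6-hydroxy-1,2,5,5-tetramethyl-1,2,3,4,5,6,7,8-octahydronaphthalen-1-yl]ethyl}but-2-enoate | C[C@@H]1CCC2=C(CC[C@@H](O)C2(C)C)[C@@]1(C)CC/C(CO)=C/C(=O)[O-].[Na+] | intermediate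
16 | 4-{2-[(1S,2R,6R)-6-hydroxy-1,2,5,5-tetramethyl-1,2,3,4,5,6,7,8-octahydronaphthalen-1-yl]ethyl}furan-2(5H)-one | C[C@@H]1CCC2=C(CC[C@@H](O)C2(C)C)[C@@]1(C)CCC1=CC(=O)OC1 | intermediate
17 | secondary ozonide of 16 (1,2,4-trioxolane bridging C5 and C10; both face isomers) | C[C@@H]1CCC23OOC(O2)(CC[C@@H](O)C3(C)C)[C@@]1(C)CCC1=CC(=O)OC1 | intermediate
18 | 4-{2-[(1S,2R,7R)-7-hydroxy-1,2,6,6-tetramethyl-5,10-dioxocyclodecyl]ethyl}furan-2(5H)-one | C[C@@H]1CCC(=O)C(C)(C)[C@H](O)CCC(=O)[C@@]1(C)CCC1=CC(=O)OC1 | intermediate
19 | cyclic phenylboronate of 20 (boron bridging O3 and O5) | C[C@@H]1CC[C@]2(OB(c3ccccc3)O4)[C@H](C[C@@H]4C2(C)C)C(=O)[C@@]1(C)CCC1=CC(=O)OC1 | intermediate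
20 | (2R,3aS,5S,6R,8aS)-2,8a-dihydroxy-1,1,5,6-tetramethyl-5-[2-(5-oxo-2,5-dihydrofuran-3-yl)ethyl]octahydroazulen-4(1H)-one | C[C@@H]1CC[C@]2(O)[C@H](C[C@@H](O)C2(C)C)C(=O)[C@@]1(C)CCC1=CC(=O)OC1 | target

**Step count and risks**

Total step count: 10. Longest linear sequence: 10 steps (from 1). No protecting group is used.

Step 10 (key step). The most likely failures are transannular aldol in the other sense (C6 onto C10), since the two halves of 18 differ only in remote substituents, and equilibration too slow for the boronate to collect the material. DBU may also deprotonate the butenolide at C16, which is more acidic than either ketone, leading to vinylogous aldol addition to C10. Dehydration to the C1=C5 enone is a further risk. Fallback (sets out from 18, returns at 20): the enolate is made regiodefined and no longer depends on equilibration. Only the C10 ketone can form a five-membered hemiketal with the C3 hydroxyl. Its acid-catalysed dehydration (pyridinium p-toluenesulfonate, toluene, 80 °C, molecular sieves) gives the bridged enol ether F1, with the double bond necessarily C1=C10 because C9 is quaternary. N-Bromosuccinimide in wet THF at 0 °C brominates C1 and returns the ketone as the α-bromo ketone F2. SmI2 (divalent samarium) in THF at −78 °C then forms the trivalent samarium enolate at C1/C10 only. Its intramolecular Reformatsky-type addition to C5, through a chelate that can include O3, should give 20.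

Step 5. The C10 cation may be captured by the C3 oxygen (bridged ether), the opened epoxide may undergo hydride shift to a ketone, or the proton may be lost from C1 so that the olefin ends at C1=C10. Fallback (sets out from 10, returns at 12): the olefin position is set thermodynamically and the side-chain olefin is allowed to move with it. The crude cyclisation product, which would contain the Δ1(10) isomer F3, is heated with RhCl3·3H2O in ethanol. This should move the ring double bond to the tetrasubstituted C5=C10 position and the allyl group to a propenyl group, giving F4. Isomerising hydroformylation of F4 (Rh(acac)(CO)2, BIPHEPHOS, CO/H2, toluene) walks the side-chain olefin back to the terminus and gives aldehyde 12.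

Step 7. Warm aqueous acid may protonate the tetrasubstituted olefin (migration, hydration) or trigger rearrangement of the homoallylic C3 carbinol, and 12 may self-condense. Fallback (sets out from 12, returns at 16, bypassing 14 and 15): the butenolide is closed by metathesis under neutral conditions. α-Methylenation of 12 with dimethylmethyleneiminium iodide and Et3N gives enal F5. Luche reduction (NaBH4, CeCl3·7H2O, MeOH, 0 °C) gives the allylic alcohol F6. Acylation of its primary hydroxyl with acryloyl chloride (Et3N, CH2Cl2, −40 °C; the hindered C3 hydroxyl should be left) gives acrylate F7. Ring-closing metathesis with the second-generation Grubbs catalyst in toluene at 80 °C gives 16.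

Step 9. Ozone may epoxidise the hindered tetrasubstituted olefin rather than cleave it, and a small excess attacks the butenolide olefin. Fallback (sets out from 16, returns at 18): cleavage in two stages. m-Chloroperbenzoic acid (CH2Cl2, NaHCO3, 0 °C), which discriminates strongly in favour of the electron-rich olefin, gives the 5,10-epoxide F8. Periodic acid (H5IO6, THF/H2O, 25 °C) then opens it and cleaves the resulting diol to 18.

**Further compounds**

F1 | step 10 | bridged enol ether of 18 (O3 bonded to C10, C1=C10) | C[C@@H]1CCC(=O)C(C)(C)[C@H]2CC=C(O2)[C@@]1(C)CCC1=CC(=O)OC1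
F2 | step 10 | 1-bromo derivative of 18 (bromine on C1, either epimer; open form) | C[C@@H]1CCC(=O)C(C)(C)[C@H](O)CC(Br)C(=O)[C@@]1(C)CCC1=CC(=O)OC1
F3 | step 5 | Δ1(10) olefin isomer of 11 (H5 cis to H3) | C[C@@H]1CC[C@H]2C(=CC[C@@H](O)C2(C)C)[C@@]1(C)CC=C
F4 | step 5 | (E)-prop-1-enyl isomer of 11 | C[C@@H]1CCC2=C(CC[C@@H](O)C2(C)C)[C@@]1(C)/C=C/C
F5 | step 7 | 4-[(1S,2R,6R)-6-hydroxy-1,2,5,5-tetramethyl-1,2,3,4,5,6,7,8-octahydronaphthalen-1-yl]-2-methylidenebutanal | C[C@@H]1CCC2=C(CC[C@@H](O)C2(C)C)[C@@]1(C)CCC(=C)C=O
F6 | step 7 | allylic alcohol from F5 (2-methylidenebutan-1-ol side chain) | C[C@@H]1CCC2=C(CC[C@@H](O)C2(C)C)[C@@]1(C)CCC(=C)CO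
F7 | step 7 | acrylate ester of F6 | C[C@@H]1CCC2=C(CC[C@@H](O)C2(C)C)[C@@]1(C)CCC(=C)COC(=O)C=C
F8 | step 9 | 5,10-epoxide of 16 (either face) | C[C@@H]1CCC23OC2(CC[C@@H](O)C3(C)C)[C@@]1(C)CCC1=CC(=O)OC1
A1 | alternative 1 | diene for ring-closing metathesis (C5 vinyl carbinol, C8 vinyl) | C[C@H](C=C)[C@](C)(CCC1=CC(=O)OC1)C(=O)[C@H]1C[C@@H](O)C(C)(C)[C@]1(O)C=C
A2 | alternative 2 | acyclic 9-bromo ketone with C5 triethylsilyl dienol ether and C3 tert-butyldimethylsilyl ether | C/C=C/C=C(\O[Si](CC)(CC)CC)C(C)(C)[C@H](O[Si](C)(C)C(C)(C)C)CCC(=O)C(C)(Br)CCC1=CC(=O)OC1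
A3 | alternative 2 | (4+3) cycloadduct (6,7-didehydro bis-silyl ether of 20) | C[C@@H]1C=C[C@]2(O[Si](CC)(CC)CC)[C@H](C[C@@H](O[Si](C)(C)C(C)(C)C)C2(C)C)C(=O)[C@@]1(C)CCC1=CC(=O)OC1
A4 | alternative 3 | decalin 5,10-diol 1-mesylate, 3-O-tert-butyldimethylsilyl ether | C[C@@H]1CC[C@@]2(O)C(C)(C)[C@H](O[Si](C)(C)C(C)(C)C)C[C@H](OS(C)(=O)=O)[C@@]2(O)[C@@]1(C)CCC1=CC(=O)OC1
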